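The rate constants were drawn at random within sensible limits, and the outcome is calculated.

A pitfall of two-phase flasks is to take the reagent in the reaction phase as a fixed share of its charge, as though the transfer stood at equilibrium at every moment, and then to treat what follows as an ordinary bimolecular reaction.

    reagent in the reaction phase ⇌ reagent in the second phase, rate k1*([reagent in the reaction phase] - [reagent in the second phase]/K1) per volume of the first phase (K1 = 6.2, k1 = 0.033 s⁻¹)
    substrate + reagent in the reaction phase → target (k2 = 19 M⁻¹ s⁻¹)
    2 reagent in the reaction phase → homo dimer (k3 = 0.13 M⁻¹ s⁻¹)
    target ⇌ isomer of the product (K4 = 2.7, k4 = 0.11 s⁻¹)

| setting | east | south-east | west |
|---|---|---|---|
| substrate | 0.25 M | 0.80 M | 2.5 M |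
| reagent in the second phase | 0.175 M | 0.175 M | 0.175 M |
| time | 40 s | 40 s | 40 s |
| volume of the second phase over the first | 0.50 | 0.50 | 0.50 |

- for a step with 2 of a species take k times the square, and two of it per event
- in the second phase: reagent in the second phase; everything else is in the first
- charges count per volume of the first phase; a concentration in a rate is the amount of a species over the volume of its own phase; every rate counts per litre of the first phase
- "hardly changes" means that all values lie within two and a half points (for a concentration: within two and a half percent of the largest)
- run time (east): 40 s

* amount of target at the end, in percent of the substrate charged for east, south-east, west, in this order
* the shape of the row from first to last (rises, then falls / falls, then rises / falls all the way / rises all the way / hardly changes)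

Two chemists dispute this flask. The first holds the transfer to be a fast pre-equilibrium, with 24.4 % of the charge standing in the reaction phase. In east the charged reagent then falls with a constant of 1.16 s⁻¹, a lifetime far shorter than 40 s, so on this view the full 0.175 M becomes target and isomer of the product. The isomerisation relaxes with a half-life of 4.60 s, short against that time, so target takes its equilibrium share of 27.0 %. That makes 0.0473 M, which is 18.9 % in east and 1.89 % in west.

The second chemist, and I with them, asks what a molecule of reagent does once it has crossed. Divide the rate of capture by the rate of capture plus return: [reagent in the reaction phase] cancels, and time stays in the ratio through [substrate]. In east, with [substrate] as charged, this gives 99.3 %, the fraction of crossing reagent that meets substrate instead of going back, which is the capture share. Capture is far faster than return, so in east the crossing is the rate-limiting step.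

The reagent in the second phase then leaves by first order, with the transfer coefficient over the partition ratio and the volume ratio, 0.0106 s⁻¹, multiplied by the capture share. My reckoning for east gives 0.0603 M of target and isomer together by 40 s, and there it stops, since it does not split that sum.

The first view keeps a region: the capture share is 0.5 at [substrate] of 0.00174 M, and far under that value return outruns capture. The charges here lie far above that.

The forecast takes the second side and gives 9 %, 2.83 %, 0.91 %, with the shape falls all the way: “the yield falls as the substrate charge rises”. The first chemist's row falls too, but stands about twice as high.

The simulation gives 9.00 %, 2.83 %, 0.908 %, shape falls all the way, so the forecast holds. In east at 40.0 s, the reagent in the second phase still holds 65.5 % of its own charge, and with 76 % of the substrate left the capture share is 99.1 %. In west the capture share with [substrate] as charged is 99.9 %, so the same first-order loss over 40 s leaves 65.3 % of the charge in the second phase, and the flask shows 65.3 % at 40.0 s.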